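**Retrosynthetic overview**
- The strategy rests on the 4-hydroxy-2-pyrone ring (O1', C2'–C6'). C2'–C3'–C4' is a malonyl unit whose C3' already carries the bridge CH2 to C8 of the chromene. C5'(CH3)–C6'(C2H5)–O1' is the enol of symmetrical pentan-3-one.
- The last disconnections are the two O–CH3 bonds (C5-OMe, C7-OMe), then C4'–C5' and O1'–C2' of the pyrone. This leads back to arylmethylmalonyl dichloride 17 (reacting through its (chlorocarbonyl)ketene 18) and silyl enol ether 16.
- 17 comes from malonic acid 14, which comes from aldehyde 9 and Meldrum's acid by reductive Knoevenagel alkylation (chain C8–CH2–C3').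
- 9 goes back by O-methylation and C8 formylation to chromene ketone 6. 6 is made from phloroglucinol by C-acylation and chromenylation with 3-methylbut-2-enal.
- Ring order: benzene ring (bought), 2H-pyran ring of the chromene (step 2), pyrone ring (step 9).

Key step: step 9

Remark: the target has no stereocentre. Locants O1–C8a are used for the chromene and O1'–C6' for the pyrone. Intermediate 13 is racemic at a centre that disappears again.

**Step 1**
Reactants: 1 phloroglucinol; 2 2-methylpropanoyl chloride
Product: 3 2-methyl-1-(2,4,6-trihydroxyphenyl)propan-1-one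
Conditions: AlCl3 (3.5 equiv), CH2Cl2–PhNO2, 0 °C → 40 °C; then ice/1 M HCl
Reagents that add atoms: none
Why: Friedel–Crafts C-acylation of the very electron-rich ring should stop after one acyl group, because the chelated aryl ketone–AlCl3 complex deactivates the ring.

**Step 2**
Reactants: 3 2-methyl-1-(2,4,6-trihydroxyphenyl)propan-1-one; 4 3-methylbut-2-enal
Product: 6 1-(5,7-dihydroxy-2,2-dimethyl-2H-chromen-6-yl)-2-methylpropan-1-one, via o-quinone methide 5 (not isolated)
Conditions: 4 (1.1 equiv), pyridine, 110 °C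
Reagents that add atoms: none
Why: Pyridine-promoted chromenylation (Knoevenagel-type condensation at a free ring carbon, loss of water to 5, oxa-6π electrocyclisation) should close on the free hydroxyl para to the acyl group, because the ortho hydroxyls are tied up in hydrogen bonding to the ketone, and this places the acyl group at C6.

**Step 3**
Reactants: 6 1-(5,7-dihydroxy-2,2-dimethyl-2H-chromen-6-yl)-2-methylpropan-1-one
Product: 8 5,7-dihydroxy-2,2-dimethyl-6-(2-methylpropanoyl)-2H-chromene-8-carbaldehyde, via aryl iminium chloride 7 (not isolated)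
Conditions: POCl3 (1.5 equiv), DMF (2 equiv), EtOAc, 0 °C → rt; then H2O
Reagents that add atoms: N,N-dimethylformamide, CN(C)C=O (formyl carbon); water, O (aldehyde oxygen)
Why: Vilsmeier–Haack formylation should attack C8, the only free aromatic position (ortho to the C7 hydroxyl and O1, para to the C5 hydroxyl), faster than the hindered C3=C4 bond or the slowly enolising isobutyryl group, and hydrolysis of 7 gives the aldehyde.

**Step 4**
Reactants: 8 5,7-dihydroxy-2,2-dimethyl-6-(2-methylpropanoyl)-2H-chromene-8-carbaldehyde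
Product: 9 5,7-dimethoxy-2,2-dimethyl-6-(2-methylpropanoyl)-2H-chromene-8-carbaldehyde
Conditions: Me2SO4 (3 equiv), K2CO3 (4 equiv), acetone, reflux
Reagents that add atoms: dimethyl sulfate, COS(=O)(=O)OC
Why: Williamson-type O-methylation with a hard electrophile in refluxing acetone overcomes the hydrogen bonds of both acidic phenols, and with every ring carbon substituted C-methylation should not compete.

**Step 5**
Reactants: 9 5,7-dimethoxy-2,2-dimethyl-6-(2-methylpropanoyl)-2H-chromene-8-carbaldehyde; 10 2,2-dimethyl-1,3-dioxane-4,6-dione (Meldrum's acid)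
Product: 12 5-{[5,7-dimethoxy-2,2-dimethyl-6-(2-methylpropanoyl)-2H-chromen-8-yl]methyl}-2,2-dimethyl-1,3-dioxane-4,6-dione, via arylidene Meldrum's acid 11 (not isolated)
Conditions: 10 (1.1 equiv), diethyl 2,6-dimethyl-1,4-dihydropyridine-3,5-dicarboxylate (Hantzsch ester, 1.1 equiv), L-proline (20 mol %), EtOH, rt → 40 °C
Reagents that add atoms: none
Why: In this organocatalytic three-component reductive alkylation, proline-catalysed Knoevenagel condensation gives the strongly electrophilic arylidene 11, which accepts hydride from the Hantzsch ester at the benzylic carbon, while the twisted aryl ketone and the chromene double bond are not hydride acceptors.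

**Step 6**
Reactants: 12 5-{[5,7-dimethoxy-2,2-dimethyl-6-(2-methylpropanoyl)-2H-chromen-8-yl]methyl}-2,2-dimethyl-1,3-dioxane-4,6-dione
Product: 14 2-{[5,7-dimethoxy-2,2-dimethyl-6-(2-methylpropanoyl)-2H-chromen-8-yl]methyl}propanedioic acid, via malonic half methyl ester 13 (not isolated)
Conditions: MeOH, reflux; then LiOH (4 equiv), THF–H2O, rt; then 1 M HCl, 0 °C, to pH 2; dry at rt
Reagents that add atoms: methanol, CO (atoms kept only in 13); lithium hydroxide, [Li+].[OH-] (oxygen of the new CO2H)
Why: Alcoholysis of the neutral monosubstituted Meldrum's acid releases acetone and gives 13, and ester saponification then completes the malonic acid, which sidesteps both the inertness of the Meldrum's acid anion to hydroxide and any hot acid that could harm the chromene or cause decarboxylation.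

**Step 7**
Reactants: 15 pentan-3-one
Product: 16 (Z)-trimethyl(pent-2-en-3-yloxy)silane
Conditions: TMSOTf (1.1 equiv), Et3N (1.3 equiv), CH2Cl2, 0 °C → rt; distil
Reagents that add atoms: trimethylsilyl trifluoromethanesulfonate, C[Si](C)(C)OS(=O)(=O)C(F)(F)F
Why: Soft enolisation and O-silylation of the symmetrical ketone can give only one constitutional silyl enol ether, expected mainly as the Z isomer, and its geometry has no bearing on step 9.

**Step 8**
Reactants: 14 2-{[5,7-dimethoxy-2,2-dimethyl-6-(2-methylpropanoyl)-2H-chromen-8-yl]methyl}propanedioic acid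
Product: 17 2-{[5,7-dimethoxy-2,2-dimethyl-6-(2-methylpropanoyl)-2H-chromen-8-yl]methyl}propanedioyl dichloride
Conditions: (COCl)2 (3 equiv), DMF (cat.), CH2Cl2, 0 °C → rt; evaporate, use at once
Reagents that add atoms: oxalyl chloride, O=C(Cl)C(Cl)=O
Why: Acid chloride formation through the catalytic chloroiminium species is established for monosubstituted malonic acids and runs at or below room temperature, so decarboxylation is avoided and all by-products leave as gases.

**Step 9**
Reactants: 17 2-{[5,7-dimethoxy-2,2-dimethyl-6-(2-methylpropanoyl)-2H-chromen-8-yl]methyl}propanedioyl dichloride; 16 (Z)-trimethyl(pent-2-en-3-yloxy)silane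
Product: 19 3-{[5,7-dimethoxy-2,2-dimethyl-6-(2-methylpropanoyl)-2H-chromen-8-yl]methyl}-6-ethyl-4-hydroxy-5-methyl-2H-pyran-2-one, via (chlorocarbonyl)ketene 18 (not isolated)
Conditions: 16 (3 equiv), toluene, N2, 0 °C → 90 °C
Reagents that add atoms: none
Why: Dichloride 17 loses HCl on warming to give (chlorocarbonyl)ketene 18, and one sacrificial equivalent of 16 takes up that HCl as Me3SiCl and pentan-3-one, which pulls the elimination forward and keeps acid away from the C3=C4 bond of the chromene. The nucleophilic carbon of 16 (future C5') adds to the central ketene carbon (future C4'), the silyl group is passed on, the resulting 1,3-diketone enolises toward C6', and this enol oxygen (O1') displaces chloride at the remaining acyl chloride carbon (C2') in a 6-exo-trig lactonisation that closes the pyrone ring, which settles as the 4-hydroxy tautomer; direct C-acylation of 16 by 17 itself would feed the same adduct. The closest known reaction type is the preparation of 4-hydroxy-2-pyrones from malonyl dichlorides or preformed (chlorocarbonyl)ketenes with silyl enol ethers or enolisable ketones. No stereocentre is created, the geometry of 16 is erased when C5' becomes part of the ring, and the symmetry of pentan-3-one fixes the C5'-methyl and C6'-ethyl pattern without any regiocontrol. The step needs C- rather than O-acylation of 16 and then ring closure through oxygen rather than through the ethyl CH2: the soft enol ether carbon matches the ketene carbon, and O-closure needs only the enol that is already conjugated with C4', whereas C-closure would call for a second, cross-conjugated enolisation. Inside the substrate the C6 ketone is twisted between two methoxy groups and the C3=C4 bond lies next to the quaternary C2, so both are far weaker nucleophiles than 16 used in excess.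

**Step 10**
Reactants: 19 3-{[5,7-dimethoxy-2,2-dimethyl-6-(2-methylpropanoyl)-2H-chromen-8-yl]methyl}-6-ethyl-4-hydroxy-5-methyl-2H-pyran-2-one
Product: 20 3-{[5,7-dihydroxy-2,2-dimethyl-6-(2-methylpropanoyl)-2H-chromen-8-yl]methyl}-6-ethyl-4-hydroxy-5-methyl-2H-pyran-2-one (target)
Conditions: BCl3 (6 equiv, 1 M in CH2Cl2), CH2Cl2, −78 °C → 0 °C; then H2O
Reagents that add atoms: none
Why: In this Lewis-acid aryl methyl ether cleavage both methoxy groups are ortho to the C6 ketone (chelation) and twisted out of the ring plane by two ortho neighbours, the two situations in which BCl3 cleaves methyl ethers fastest, so the low temperature should spare the chromene and the pyrone.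

**Compound list**
1 | phloroglucinol | Oc1cc(O)cc(O)c1 | starting material
2 | 2-methylpropanoyl chloride | CC(C)C(Cl)=O | starting material
3 | 2-methyl-1-(2,4,6-trihydroxyphenyl)propan-1-one | CC(C)C(=O)c1c(O)cc(O)cc1O | intermediate
4 | 3-methylbut-2-enal | CC(C)=CC=O | starting material
5 | o-quinone methide, not isolated: 3,5-dihydroxy-6-(3-methylbut-2-en-1-ylidene)-4-(2-methylpropanoyl)cyclohexa-2,4-dien-1-one | CC(C)C(=O)C1=C(O)C(=CC=C(C)C)C(=O)C=C1O | intermediate
6 | 1-(5,7-dihydroxy-2,2-dimethyl-2H-chromen-6-yl)-2-methylpropan-1-one | CC(C)C(=O)c1c(O)cc2OC(C)(C)C=Cc2c1O | intermediate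
7 | aryl iminium chloride, not isolated: [5,7-dihydroxy-2,2-dimethyl-6-(2-methylpropanoyl)-2H-chromen-8-yl]methylidene(dimethyl)ammonium chloride | CC(C)C(=O)c1c(O)c(C=[N+](C)C)c2OC(C)(C)C=Cc2c1O.[Cl-] | intermediate
8 | 5,7-dihydroxy-2,2-dimethyl-6-(2-methylpropanoyl)-2H-chromene-8-carbaldehyde | CC(C)C(=O)c1c(O)c(C=O)c2OC(C)(C)C=Cc2c1O | intermediate
9 | 5,7-dimethoxy-2,2-dimethyl-6-(2-methylpropanoyl)-2H-chromene-8-carbaldehyde | CC(C)C(=O)c1c(OC)c(C=O)c2OC(C)(C)C=Cc2c1OC | intermediate
10 | 2,2-dimethyl-1,3-dioxane-4,6-dione (Meldrum's acid) | CC1(C)OC(=O)CC(=O)O1 | starting material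
11 | arylidene Meldrum's acid, not isolated: 5-{[5,7-dimethoxy-2,2-dimethyl-6-(2-methylpropanoyl)-2H-chromen-8-yl]methylidene}-2,2-dimethyl-1,3-dioxane-4,6-dione | CC(C)C(=O)c1c(OC)c(C=C3C(=O)OC(C)(C)OC3=O)c2OC(C)(C)C=Cc2c1OC | intermediate
12 | 5-{[5,7-dimethoxy-2,2-dimethyl-6-(2-methylpropanoyl)-2H-chromen-8-yl]methyl}-2,2-dimethyl-1,3-dioxane-4,6-dione | CC(C)C(=O)c1c(OC)c(CC3C(=O)OC(C)(C)OC3=O)c2OC(C)(C)C=Cc2c1OC | intermediate
13 | malonic half methyl ester, not isolated, racemic: 2-{[5,7-dimethoxy-2,2-dimethyl-6-(2-methylpropanoyl)-2H-chromen-8-yl]methyl}-3-methoxy-3-oxopropanoic acid | CC(C)C(=O)c1c(OC)c(CC(C(=O)O)C(=O)OC)c2OC(C)(C)C=Cc2c1OC | intermediate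
14 | 2-{[5,7-dimethoxy-2,2-dimethyl-6-(2-methylpropanoyl)-2H-chromen-8-yl]methyl}propanedioic acid | CC(C)C(=O)c1c(OC)c(CC(C(=O)O)C(=O)O)c2OC(C)(C)C=Cc2c1OC | intermediate
15 | pentan-3-one | CCC(=O)CC | starting material
16 | (Z)-trimethyl(pent-2-en-3-yloxy)silane | C/C=C(/CC)O[Si](C)(C)C | intermediate
17 | 2-{[5,7-dimethoxy-2,2-dimethyl-6-(2-methylpropanoyl)-2H-chromen-8-yl]methyl}propanedioyl dichloride | CC(C)C(=O)c1c(OC)c(CC(C(Cl)=O)C(Cl)=O)c2OC(C)(C)C=Cc2c1OC | intermediate
18 | (chlorocarbonyl)ketene, not isolated: 2-{[5,7-dimethoxy-2,2-dimethyl-6-(2-methylpropanoyl)-2H-chromen-8-yl]methyl}-3-oxoprop-2-enoyl chloride | CC(C)C(=O)c1c(OC)c(CC(=C=O)C(Cl)=O)c2OC(C)(C)C=Cc2c1OC | intermediate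
19 | 3-{[5,7-dimethoxy-2,2-dimethyl-6-(2-methylpropanoyl)-2H-chromen-8-yl]methyl}-6-ethyl-4-hydroxy-5-methyl-2H-pyran-2-one | CCc1oc(=O)c(Cc2c(OC)c(C(=O)C(C)C)c(OC)c3c2OC(C)(C)C=C3)c(O)c1C | intermediate
20 | 3-{[5,7-dihydroxy-2,2-dimethyl-6-(2-methylpropanoyl)-2H-chromen-8-yl]methyl}-6-ethyl-4-hydroxy-5-methyl-2H-pyran-2-one | CCc1oc(=O)c(Cc2c(O)c(C(=O)C(C)C)c(O)c3c2OC(C)(C)C=C3)c(O)c1C | target

**Step count**
Total step count: 10.
Longest linear sequence: 9 (steps 1–6, 8, 9, 10).

**Steps most likely to fail**

**Step 9.**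
- What may go wrong: the acyl ketene may be consumed before C-acylation. The neighbouring ether oxygens (C7-OMe or O1) may attack the ketene or acyl chloride with dealkylative lactonisation. The ketene may self-condense, or the enol ether may be O-acylated.
- Fallback (sets out from 16 and 9, comes back at 19): the pyrone is built first and the bridge is made afterwards.
  - 16 and malonyl dichloride (Et2O, −78 °C → rt) should give 6-ethyl-4-hydroxy-5-methyl-2H-pyran-2-one F1, by the same type of annulation on an unhindered partner.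
  - F1, aldehyde 9, Hantzsch ester and L-proline (CH2Cl2, rt) then undergo Knoevenagel condensation to the 3-arylidenepyran-2,4-dione F2. F2 is reduced in the flask by hydride transfer to 19.
  - The bridge carbon is already bound to C8, so no symmetrical methylene-bridged dimer can arise.

**Step 10.**
- What may go wrong: cleavage may stop after the first methyl ether. The Lewis acid and the HCl it carries may also add to or open the 2H-pyran ring.
- Fallback (sets out from 8, comes back at 20): the phenols are masked as allyl ethers, which come off under neutral conditions.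
  - 8 with allyl bromide and K2CO3 in DMF should give the 5,7-bis(allyloxy) aldehyde F3.
  - The conditions of steps 5, 6, 8 and 9 then lead through the arylidene Meldrum's acid F4 (not isolated), the arylmethyl Meldrum's acid F5, the half methyl ester F6 (not isolated), the malonic acid F7, the dichloride F8 and its (chlorocarbonyl)ketene F9 (not isolated). The end point of this sequence is the 5,7-di-O-allyl ether of the target F10.
  - Pd(PPh3)4 (zerovalent palladium, 5 mol %) and excess morpholine in THF at room temperature transfer both allyl groups to the amine (Tsuji–Trost-type deallylation) and give 20 without any acid.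

**Step 2.**
- What may go wrong: the o-quinone methide may close on a chelated ortho hydroxyl, which gives poor regioselectivity between the 6-acyl and 8-acyl series. A second chromenylation may also occur.
- Fallback (sets out from 3, comes back at 6): the ring oxygen is fixed before the ring is closed.
  - The most acidic, non-chelated 4-hydroxyl of 3 is O-alkylated with 3-chloro-3-methylbut-1-yne (DBU, CuCl2 cat., MeCN, 0 °C). This gives 1-[2,6-dihydroxy-4-(2-methylbut-3-yn-2-yloxy)phenyl]-2-methylpropan-1-one F11.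
  - Heating in xylene (140 °C) brings about the aryl propargyl ether Claisen rearrangement, hydrogen shift and oxa-6π closure.
  - The two positions ortho to the ether are equivalent by symmetry, so only 6 should form.

**Further compounds**
F1 | step 9 | 6-ethyl-4-hydroxy-5-methyl-2H-pyran-2-one | CCc1oc(=O)cc(O)c1C
F2 | step 9 | 3-{[5,7-dimethoxy-2,2-dimethyl-6-(2-methylpropanoyl)-2H-chromen-8-yl]methylidene}-6-ethyl-5-methyl-2H-pyran-2,4(3H)-dione (not isolated) | CCC1=C(C)C(=O)C(=Cc2c(OC)c(C(=O)C(C)C)c(OC)c3c2OC(C)(C)C=C3)C(=O)O1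
F3 | step 10 | 2,2-dimethyl-6-(2-methylpropanoyl)-5,7-bis(prop-2-en-1-yloxy)-2H-chromene-8-carbaldehyde | CC(C)C(=O)c1c(OCC=C)c(C=O)c2OC(C)(C)C=Cc2c1OCC=C
F4 | step 10 | 5-{[2,2-dimethyl-6-(2-methylpropanoyl)-5,7-bis(prop-2-en-1-yloxy)-2H-chromen-8-yl]methylidene}-2,2-dimethyl-1,3-dioxane-4,6-dione (not isolated) | CC(C)C(=O)c1c(OCC=C)c(C=C3C(=O)OC(C)(C)OC3=O)c2OC(C)(C)C=Cc2c1OCC=C
F5 | step 10 | 5-{[2,2-dimethyl-6-(2-methylpropanoyl)-5,7-bis(prop-2-en-1-yloxy)-2H-chromen-8-yl]methyl}-2,2-dimethyl-1,3-dioxane-4,6-dione | CC(C)C(=O)c1c(OCC=C)c(CC3C(=O)OC(C)(C)OC3=O)c2OC(C)(C)C=Cc2c1OCC=C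
F6 | step 10 | 2-{[2,2-dimethyl-6-(2-methylpropanoyl)-5,7-bis(prop-2-en-1-yloxy)-2H-chromen-8-yl]methyl}-3-methoxy-3-oxopropanoic acid (racemic, not isolated) | CC(C)C(=O)c1c(OCC=C)c(CC(C(=O)O)C(=O)OC)c2OC(C)(C)C=Cc2c1OCC=C
F7 | step 10 | 2-{[2,2-dimethyl-6-(2-methylpropanoyl)-5,7-bis(prop-2-en-1-yloxy)-2H-chromen-8-yl]methyl}propanedioic acid | CC(C)C(=O)c1c(OCC=C)c(CC(C(=O)O)C(=O)O)c2OC(C)(C)C=Cc2c1OCC=C
F8 | step 10 | 2-{[2,2-dimethyl-6-(2-methylpropanoyl)-5,7-bis(prop-2-en-1-yloxy)-2H-chromen-8-yl]methyl}propanedioyl dichloride | CC(C)C(=O)c1c(OCC=C)c(CC(C(Cl)=O)C(Cl)=O)c2OC(C)(C)C=Cc2c1OCC=C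
F9 | step 10 | 2-{[2,2-dimethyl-6-(2-methylpropanoyl)-5,7-bis(prop-2-en-1-yloxy)-2H-chromen-8-yl]methyl}-3-oxoprop-2-enoyl chloride (not isolated) | CC(C)C(=O)c1c(OCC=C)c(CC(=C=O)C(Cl)=O)c2OC(C)(C)C=Cc2c1OCC=C
F10 | step 10 | 3-{[2,2-dimethyl-6-(2-methylpropanoyl)-5,7-bis(prop-2-en-1-yloxy)-2H-chromen-8-yl]methyl}-6-ethyl-4-hydroxy-5-methyl-2H-pyran-2-one | CCc1oc(=O)c(Cc2c(OCC=C)c(C(=O)C(C)C)c(OCC=C)c3c2OC(C)(C)C=C3)c(O)c1C
F11 | step 2 | 1-[2,6-dihydroxy-4-(2-methylbut-3-yn-2-yloxy)phenyl]-2-methylpropan-1-one | CC(C)C(=O)c1c(O)cc(OC(C)(C)C#C)cc1O
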